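**Retrosynthetic overview**

1. The butenolide is attached last: C12–C13 is cut to a C9-vinyl triol plus 3-bromofuran-2(5H)-one (hydroboration, B-alkyl Suzuki), because the lactone would not survive the hydride step.
2. The triol comes from one LiAlH4 reduction of a 3-oxo decalin diester (C3 carbinol, C19 and C17 carbinols, auxiliary released), after C8 has been equilibrated to the equatorial ester.
3. Key disconnection C4–C5: one-electron oxidation turns the enolate carbon C4 of a 2-methyl-3-oxo ester into an enolonium-type radical that bonds to the alkene carbon C5; both carbons are normally nucleophilic.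
4. Ring order: ring A closes first (C4–C5), then ring B (C10–C9) onto a (Z)-dienoate, in the same flask; C4, C5, C10 and C9 are set there, and C17 arrives already oxidised.
5. The acyclic precursor comes from γ-alkylation of a chiral 2-methylacetoacetate dianion (C1–C2) with an (E)-allylic bromide, itself made by Still–Gennari olefination of acrolein (C8=C9), SeO2 oxidation and bromination.

Labdane numbering (C1–C20) is used for all carbons, also in the acyclic precursors.

Assumption: the free C4 radical of the (1S,2R,5S)-8-phenylmenthyl ester is shielded by the phenyl ring on the face that leaves the ent-labdane (10α-methyl) series, the mirror image of the induction recalled for the antipodal ester in podocarpate work; if the sense were reversed, the antipodal auxiliary would be used with no other change.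

**Route**

Step 1
Reactants: 1 methyl 2-[bis(2,2,2-trifluoroethoxy)phosphoryl]acetate; 2 5-bromo-2-methylpent-2-ene
Product: 3 methyl 2-[bis(2,2,2-trifluoroethoxy)phosphoryl]-6-methylhept-5-enoate (racemic)
Conditions: NaH (1.05 equiv), NaI (0.1 equiv), DMSO, 0 °C → 50 °C
Reagents that add atoms: none
Why: SN2 C-alkylation of the stabilised phosphonoacetate carbanion by a primary bromide under iodide catalysis, with the second alkylation slowed by sterics; the new CH centre is destroyed in step 2.

Step 2
Reactants: 3 methyl 2-[bis(2,2,2-trifluoroethoxy)phosphoryl]-6-methylhept-5-enoate; 4 acrolein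
Product: 5 methyl (2Z)-2-(4-methylpent-3-en-1-yl)penta-2,4-dienoate
Conditions: KN(SiMe3)2 (1.05 equiv), 18-crown-6 (3 equiv), THF, −78 °C; then 4 (1.5 equiv), −78 °C
Reagents that add atoms: none
Why: Still–Gennari variant of the Horner–Wadsworth–Emmons olefination, where the electron-poor phosphonate and the crown-separated potassium ion make elimination faster than adduct equilibration, so the ester ends cis to the vinyl group (2Z).

Step 3
Reactants: 5 methyl (2Z)-2-(4-methylpent-3-en-1-yl)penta-2,4-dienoate
Product: 6 methyl (2Z)-2-[(3E)-5-hydroxy-4-methylpent-3-en-1-yl]penta-2,4-dienoate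
Conditions: SeO2 (0.1 equiv), t-BuOOH (3 equiv), salicylic acid (0.1 equiv), CH2Cl2, 0 °C → rt
Reagents that add atoms: tert-butyl hydroperoxide, CC(C)(C)OO (oxygen atom, relayed by catalytic SeO2)
Why: catalytic SeO2 allylic oxidation (ene reaction, then [2,3]-sigmatropic shift) attacks only the electron-rich trisubstituted alkene and, as usual for gem-dimethyl alkenes, the methyl trans to the chain, giving the (E)-allylic alcohol.

Step 4
Reactants: 6 methyl (2Z)-2-[(3E)-5-hydroxy-4-methylpent-3-en-1-yl]penta-2,4-dienoate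
Product: 7 methyl (2Z)-2-[(3E)-5-bromo-4-methylpent-3-en-1-yl]penta-2,4-dienoate
Conditions: CBr4 (1.2 equiv), PPh3 (1.25 equiv), CH2Cl2, 0 °C
Reagents that add atoms: carbon tetrabromide, BrC(Br)(Br)Br
Why: Appel bromination displaces the primary alkoxyphosphonium by SN2 under neutral conditions, so both alkene geometries are kept.

Step 5
Reactants: 8 ethyl 2-methyl-3-oxobutanoate; 9 (+)-8-phenylmenthol, (1S,2R,5S)-5-methyl-2-(2-phenylpropan-2-yl)cyclohexan-1-ol
Product: 10 (1S,2R,5S)-5-methyl-2-(2-phenylpropan-2-yl)cyclohexyl 2-methyl-3-oxobutanoate (epimers at the acidic C2 of the acyl chain)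
Conditions: DMAP (0.3 equiv), toluene, reflux, 4 Å sieves, removal of EtOH
Reagents that add atoms: none
Why: DMAP-catalysed transesterification of a β-keto ester (through the acylketene) is driven by loss of ethanol and leaves the carbinol stereocentres untouched.

Step 6
Reactants: 10 (1S,2R,5S)-5-methyl-2-(2-phenylpropan-2-yl)cyclohexyl 2-methyl-3-oxobutanoate; 7 methyl (2Z)-2-[(3E)-5-bromo-4-methylpent-3-en-1-yl]penta-2,4-dienoate
Product: 12 (1S,2R,5S)-5-methyl-2-(2-phenylpropan-2-yl)cyclohexyl (6E,10Z)-10-(methoxycarbonyl)-2,6-dimethyl-3-oxotrideca-6,10,12-trienoate, via dilithium dienolate 11 (not isolated)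
Conditions: LiN(iPr)2 (2.1 equiv), THF, 0 °C; then 7, −78 → 0 °C; 1 M HCl quench
Reagents that add atoms: none
Why: Huckin–Weiler γ-alkylation of the acetoacetate dianion, whose terminal carbanion (C2) displaces the allylic bromide by SN2 faster than it adds to the hindered dienoate; C4 stays an epimer mixture that is planarised in step 7.

Step 7
Reactants: 12 (1S,2R,5S)-5-methyl-2-(2-phenylpropan-2-yl)cyclohexyl (6E,10Z)-10-(methoxycarbonyl)-2,6-dimethyl-3-oxotrideca-6,10,12-trienoate
Product: 13 1-[(1S,2R,5S)-5-methyl-2-(2-phenylpropan-2-yl)cyclohexyl] 6-methyl (1S,4aS,5R,6R,8aS)-5-ethenyl-1,4a-dimethyl-2-oxodecahydronaphthalene-1,6-dicarboxylate (labdane 4S,5S,8R,9R,10S; C8 ester axial; some 14 expected alongside)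
Conditions: Mn(OAc)3·2H2O (2.5 equiv), degassed EtOH (0.02 M), 40 °C, argon
Reagents that add atoms: none
Why: Proposed new method: oxidation of the manganese enolate makes C4 an electrophilic α-keto-ester radical (enolonium equivalent) that adds 6-endo to C5 of the (E)-alkene through a chair with the ester axial and on the face not shielded by the auxiliary phenyl ring (C4, C5, C10), the nucleophilic tertiary C10 radical then closes ring B 6-endo on the β-carbon of the (Z)-dienoate (polarity matched; the vinyl group, trans to C7 in the alkene, becomes equatorial at C9), and the electrophilic C8 α-ester radical is quenched by hydrogen abstraction from ethanol, mainly from the face away from the axial C10 methyl; the closest known chemistry is the Mn(OAc)3 oxidative polyene cyclisation of 2-methyl-3-oxo esters with 8-phenylmenthyl control, joined to the acceptor-alkene terminators of polarity-alternating radical polycyclisations.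

Step 8
Reactants: 13 the C8-axial keto diester
Product: 14 1-[(1S,2R,5S)-5-methyl-2-(2-phenylpropan-2-yl)cyclohexyl] 6-methyl (1S,4aS,5R,6S,8aS)-5-ethenyl-1,4a-dimethyl-2-oxodecahydronaphthalene-1,6-dicarboxylate (labdane 4S,5S,8S,9R,10S; C8 ester equatorial)
Conditions: KOtBu (0.2 equiv), t-BuOH–THF (1:1), 40 °C; pH 7 buffer
Reagents that add atoms: none
Why: thermodynamic epimerisation through the C8 ester enolate relieves the 1,3-diaxial clash of the axial ester with the C10 methyl and leaves the ester equatorial, trans to the C9 vinyl group (8S), while bulky tert-butoxide should not open the ring A keto ester by retro-Claisen attack.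

Step 9
Reactants: 14 the C8-equatorial keto diester
Product: 15 (1R,2R,4aS,5R,6S,8aS)-5-ethenyl-1,6-bis(hydroxymethyl)-1,4a-dimethyldecahydronaphthalen-2-ol (labdane 3R,4R,5S,8S,9R,10S)
Conditions: LiAlH4 (6 equiv), THF, 0 °C → reflux; Fieser work-up; 9 recovered by chromatography
Reagents that add atoms: none
Why: exhaustive hydride reduction in which the C3 ketone is attacked axially, on the face opposite the axial C4 ester, to give the equatorial 3R alcohol cis to C19, and both esters (the hindered auxiliary ester helped by the neighbouring alkoxyaluminate) go to primary alcohols while the vinyl group is inert.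

Step 10
Reactants: 15 the C9-vinyl triol; 16 3-bromofuran-2(5H)-one
Product: 18 14-deoxy-17-hydroxyandrographolide, 3-{2-[(1R,2S,4aS,5R,6R,8aS)-6-hydroxy-2,5-bis(hydroxymethyl)-5,8a-dimethyldecahydronaphthalen-1-yl]ethyl}furan-2(5H)-one, via alkylborane 17 (not isolated)
Conditions: 9-BBN (5 equiv), THF, 0 °C → rt; then 16 (1.5 equiv), Pd(dppf)Cl2·CH2Cl2 (10 mol%), AsPh3 (10 mol%), 3 M aq K3PO4, DMF, rt
Reagents that add atoms: none
Why: anti-Markovnikov hydroboration of the only alkene puts boron on C12 (excess reagent covers the three hydroxyl groups, whose O–B bonds the aqueous base cleaves), and B-alkyl Suzuki–Miyaura coupling with the α-bromo enoate, which adds readily to zerovalent palladium, forms C12–C13 without touching a stereocentre.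

**Compound list**

1 | methyl 2-[bis(2,2,2-trifluoroethoxy)phosphoryl]acetate | COC(=O)CP(=O)(OCC(F)(F)F)OCC(F)(F)F | starting material
2 | 5-bromo-2-methylpent-2-ene | CC(C)=CCCBr | starting material
3 | methyl 2-[bis(2,2,2-trifluoroethoxy)phosphoryl]-6-methylhept-5-enoate (racemic) | COC(=O)C(CCC=C(C)C)P(=O)(OCC(F)(F)F)OCC(F)(F)F | intermediate
4 | acrolein | C=CC=O | starting material
5 | methyl (2Z)-2-(4-methylpent-3-en-1-yl)penta-2,4-dienoate | COC(=O)/C(CCC=C(C)C)=C\C=C | intermediate
6 | methyl (2Z)-2-[(3E)-5-hydroxy-4-methylpent-3-en-1-yl]penta-2,4-dienoate | COC(=O)/C(CC/C=C(\C)CO)=C\C=C | intermediate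
7 | methyl (2Z)-2-[(3E)-5-bromo-4-methylpent-3-en-1-yl]penta-2,4-dienoate | COC(=O)/C(CC/C=C(\C)CBr)=C\C=C | intermediate
8 | ethyl 2-methyl-3-oxobutanoate | CCOC(=O)C(C)C(C)=O | starting material
9 | (+)-8-phenylmenthol, (1S,2R,5S)-5-methyl-2-(2-phenylpropan-2-yl)cyclohexan-1-ol | O[C@H]1C[C@@H](C)CC[C@@H]1C(C)(C)c1ccccc1 | starting material
10 | (1S,2R,5S)-5-methyl-2-(2-phenylpropan-2-yl)cyclohexyl 2-methyl-3-oxobutanoate | CC(=O)C(C)C(=O)O[C@H]1C[C@@H](C)CC[C@@H]1C(C)(C)c1ccccc1 | intermediate
11 | dilithium dienolate of 10 | [Li+].[Li+].C=C([O-])C(C)=C([O-])O[C@H]1C[C@@H](C)CC[C@@H]1C(C)(C)c1ccccc1 | intermediate (not isolated)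
12 | (1S,2R,5S)-5-methyl-2-(2-phenylpropan-2-yl)cyclohexyl (6E,10Z)-10-(methoxycarbonyl)-2,6-dimethyl-3-oxotrideca-6,10,12-trienoate | COC(=O)/C(CC/C=C(\C)CCC(=O)C(C)C(=O)O[C@H]1C[C@@H](C)CC[C@@H]1C(C)(C)c1ccccc1)=C\C=C | intermediate
13 | keto diester, C8 ester axial (labdane 4S,5S,8R,9R,10S) | C[C@]1(C(=O)O[C@H]3C[C@@H](C)CC[C@@H]3C(C)(C)c3ccccc3)[C@H]2CC[C@@H](C(=O)OC)[C@@H](C=C)[C@]2(C)CCC1=O | intermediate
14 | keto diester, C8 ester equatorial (labdane 4S,5S,8S,9R,10S) | C[C@]1(C(=O)O[C@H]3C[C@@H](C)CC[C@@H]3C(C)(C)c3ccccc3)[C@H]2CC[C@H](C(=O)OC)[C@@H](C=C)[C@]2(C)CCC1=O | intermediate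
15 | (1R,2R,4aS,5R,6S,8aS)-5-ethenyl-1,6-bis(hydroxymethyl)-1,4a-dimethyldecahydronaphthalen-2-ol | C[C@]1(CO)[C@H]2CC[C@H](CO)[C@@H](C=C)[C@]2(C)CC[C@H]1O | intermediate
16 | 3-bromofuran-2(5H)-one | O=C1OCC=C1Br | starting material
17 | 9-{2-[(1R,2S,4aS,5R,6R,8aS)-6-hydroxy-2,5-bis(hydroxymethyl)-5,8a-dimethyldecahydronaphthalen-1-yl]ethyl}-9-borabicyclo[3.3.1]nonane | C[C@]1(CO)[C@H]2CC[C@H](CO)[C@@H](CCB3C4CCCC3CCC4)[C@]2(C)CC[C@H]1O | intermediate (not isolated)
18 | 14-deoxy-17-hydroxyandrographolide | C[C@]1(CO)[C@H]2CC[C@H](CO)[C@@H](CCC3=CCOC3=O)[C@]2(C)CC[C@H]1O | target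

**Step count and risks**

Total steps: 10. Longest linear sequence: 9 (steps 1–4, then 6–10); step 5 is a one-step side branch.

The three steps most likely to fail are 7, 8 and 10.

Step 7 (oxidative bicyclisation). Enolisation of the α-methyl keto ester may be slow, the C10 radical may be quenched before it reaches the dienoate, or facial control may be poor. The fallback generates the same enolonium-type radical reductively. Starting from 12, bromination at C4 (NaH, then N-bromosuccinimide, THF, −78 °C) gives the 2-bromo-2-methyl-3-oxo ester F1. Et3B/air-initiated atom-transfer bicyclisation (benzene, rt, no Lewis acid so that the ester stays axial) gives the 8-bromo decalin diester F2. Bu3SnH/AIBN (benzene, 80 °C) then replaces bromine by hydrogen and returns to 13, which continues with step 8.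

Step 8 (C8 epimerisation). Base may open ring A by retro-Claisen cleavage or fail to equilibrate the hindered ester. The fallback removes the ketone first. Starting from 13, NaBH4 (MeOH, 0 °C) gives the 3-hydroxy diester with axial C8 ester F3, in which retro-Claisen cleavage is no longer possible. NaOMe in MeOH at 50 °C then epimerises C8 to the 3-hydroxy diester with equatorial C8 ester F4, and LiAlH4 in refluxing THF reduces both esters, coming back to the route at 15.

Step 10 (butenolide attachment). The base-sensitive bromobutenolide or the free triol may spoil the Suzuki coupling. The fallback changes the bond-forming mode. Starting from 15, the alkylborane 17 is iodinated in the flask (I2, NaOMe, MeOH, 0 °C) to the primary iodide F5. A reductive cross-electrophile coupling of F5 with 16 (NiI2 10 mol%, 4,4'-di-tert-butyl-2,2'-bipyridine, Zn powder, DMA, rt), which tolerates free hydroxyl groups, then gives 18 directly.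

**Further compounds**

F1 | step 7 | (1S,2R,5S)-5-methyl-2-(2-phenylpropan-2-yl)cyclohexyl (6E,10Z)-2-bromo-10-(methoxycarbonyl)-2,6-dimethyl-3-oxotrideca-6,10,12-trienoate | COC(=O)/C(CC/C=C(\C)CCC(=O)C(C)(Br)C(=O)O[C@H]1C[C@@H](C)CC[C@@H]1C(C)(C)c1ccccc1)=C\C=C
F2 | step 7 | 8-bromo keto diester (labdane numbering, C8 configuration not defined) | C[C@]1(C(=O)O[C@H]3C[C@@H](C)CC[C@@H]3C(C)(C)c3ccccc3)[C@H]2CCC(Br)(C(=O)OC)[C@@H](C=C)[C@]2(C)CCC1=O
F3 | step 8 | 3-hydroxy diester with axial C8 ester | C[C@]1(C(=O)O[C@H]3C[C@@H](C)CC[C@@H]3C(C)(C)c3ccccc3)[C@H]2CC[C@@H](C(=O)OC)[C@@H](C=C)[C@]2(C)CC[C@H]1O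
F4 | step 8 | 3-hydroxy diester with equatorial C8 ester | C[C@]1(C(=O)O[C@H]3C[C@@H](C)CC[C@@H]3C(C)(C)c3ccccc3)[C@H]2CC[C@H](C(=O)OC)[C@@H](C=C)[C@]2(C)CC[C@H]1O
F5 | step 10 | (1R,2R,4aS,5R,6S,8aS)-1,6-bis(hydroxymethyl)-5-(2-iodoethyl)-1,4a-dimethyldecahydronaphthalen-2-ol | C[C@]1(CO)[C@H]2CC[C@H](CO)[C@@H](CCI)[C@]2(C)CC[C@H]1O
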